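**Plan**
1. Retrosynthesis: the γ-lactone is opened at O–C12 and taken back, through oxidation level and hydroboration, to a C7 isopropenyl group and a C6 silyl ether. The acetates go back to carbinols and the C9 carbinol to the C9 enone.
2. Enabling feature: in the ten-membered ring C1–C10, the oxygenated carbon C9, the methylene C8 and the methine C7 (the only ring atom with a side chain, C11–C13 of the lactone ring) then read C9(=O)–C8H2–C7H–C11(=C12H2)CH3, a γ,δ-unsaturated ketone. A retro-Claisen cut of C7–C8 joins O to C12, draws O, C12 and C11 into the ring and puts C8 outside, giving a 12-membered 2-methylene oxacycle, that is, a methylenated macrolactone.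
3. The macrolactone is cut at C6–C7 (alkenyl iodide plus enal) and at the C12–O ester bond. This gives a Z-acid (C9, C10, C1–C6) and (E)-3-iodo-2-methylallyl alcohol (C7, C11–C13). The acid comes from a C5 enal, an allyl group and a methacryloyl group.
4. Forward order: temporary six-membered lactone (metathesis, fixes Z-C1=C10), open chain, ester, 12-membered lactone, methylenation, contraction to the ten-membered carbocycle, γ-lactone last.
5. Stereochemistry: C3 by catalytic asymmetric allylation and C6 by ligand-controlled chromium addition. C7 is relayed from C6 in the rearrangement and C11 from C6/C7 in the hydroboration. C9 is set by oxazaborolidine reduction. E-C4=C5 is bought, and E-C7=C11 (consumed later) comes from carboalumination.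

Key step: step 11

Remark on locants: C1–C15 are the germacrane locants of the target. The ring is C1–C10. The lactone O sits on C6, C11 on C7, C12 is the lactone C=O, C13 the methyl on C11, C14 the methyl on C10 and C15 the methyl on C4. The acetates are on C3 and C9.
Assumption: (2E)-4-acetoxy-2-methylbut-2-enal, the C5 aldehyde of industrial vitamin A acetate manufacture, is taken as purchasable. It is otherwise one SeO2 oxidation away from prenyl acetate.

**Step 1**
Reactants: 1 (2E)-4-acetoxy-2-methylbut-2-enal; 2 allyltributylstannane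
Product: 3 (2E,4S)-4-hydroxy-3-methylhepta-2,6-dien-1-yl acetate
Conditions: (S)-BINOL (20 mol %), Ti(OiPr)4 (10 mol %), 4 Å MS, CH2Cl2, −20 °C; aq NaHCO3
Reagents that add atoms: none
Why: Keck asymmetric allylation, in which the (S)-BINOL–titanium Lewis acid should expose the Si face of the 2-methyl-2-enal to the stannane and set C3 as S, as it does for closely related 2-methyl enals, while the allylic acetate is inert to this mild catalyst.

**Step 2**
Reactants: 3 (2E,4S)-4-hydroxy-3-methylhepta-2,6-dien-1-yl acetate; 4 methacryloyl chloride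
Product: 5 (2E,4S)-1-acetoxy-3-methylhepta-2,6-dien-4-yl methacrylate
Conditions: Et3N, DMAP (cat.), CH2Cl2, 0 °C
Reagents that add atoms: none
Why: DMAP-catalysed O-acylation of a secondary allylic alcohol, which brings in C9, C10 and C14 and touches no stereocentre.

**Step 3**
Reactants: 5 (2E,4S)-1-acetoxy-3-methylhepta-2,6-dien-4-yl methacrylate
Product: 6 (6S)-6-[(2E)-4-acetoxybut-2-en-2-yl]-3-methyl-5,6-dihydro-2H-pyran-2-one
Conditions: second-generation Grubbs catalyst (5 mol %), CH2Cl2, reflux
Reagents that add atoms: none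
Why: Ring-closing metathesis of the monosubstituted alkene with the methacrylate; the six-membered ring can hold only a cis double bond, so the C1=C10 geometry (C2 and C9 cis) is fixed here, and the trisubstituted C4=C5 alkene is too hindered to take part.

**Step 4**
Reactants: 6 (6S)-6-[(2E)-4-acetoxybut-2-en-2-yl]-3-methyl-5,6-dihydro-2H-pyran-2-one
Product: 9 (2Z,5S,6E)-2,6-dimethyl-5,8-bis(triethylsilyloxy)octa-2,6-dienoic acid, via lithium dihydroxycarboxylate 7 (not isolated), via tris(triethylsilyl) derivative 8 (not isolated)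
Conditions: LiOH, THF/H2O, 0 °C to rt, evaporate; TESCl, imidazole, DMF, 0 °C to rt; K2CO3, MeOH/THF/H2O, 0 °C; pH 5.5 buffer
Reagents that add atoms: lithium hydroxide [Li+].[OH-]; chlorotriethylsilane CC[Si](Cl)(CC)CC
Why: Saponification of lactone and acetate, exhaustive silylation and selective hydrolysis of the labile silyl ester (the standard hydroxy-acid protection sequence); silylating the carboxylate salt before any acidification should prevent relactonisation, and neither C3 nor the Z-alkene is affected.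

**Step 5**
Reactants: 10 prop-2-yn-1-ol
Product: 12 (2E)-3-iodo-2-methylprop-2-en-1-ol, via alkenylalane 11 (not isolated)
Conditions: Me3Al, Cp2ZrCl2 (25 mol %), CH2Cl2, 0 °C to rt; I2, THF, −30 °C; aq K2CO3
Reagents that add atoms: trimethylaluminium C[Al](C)C; iodine [I][I]
Why: Negishi zirconium-catalysed carboalumination, a syn addition of methyl and aluminium to the terminal alkyne with aluminium at the terminus, followed by iodinolysis with retention, should give only the E-iodide.

**Step 6**
Reactants: 9 (2Z,5S,6E)-2,6-dimethyl-5,8-bis(triethylsilyloxy)octa-2,6-dienoic acid; 12 (2E)-3-iodo-2-methylprop-2-en-1-ol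
Product: 13 (2E)-3-iodo-2-methylprop-2-en-1-yl (2Z,5S,6E)-2,6-dimethyl-5,8-bis(triethylsilyloxy)octa-2,6-dienoate
Conditions: PPh3, DIAD, toluene, 0 °C
Reagents that add atoms: none
Why: Mitsunobu esterification activates the primary allylic alcohol and not the acid, so the isomerisation-prone Z-2-methyl-2-enoic acid never passes through an activated acyl species.

**Step 7**
Reactants: 13 (2E)-3-iodo-2-methylprop-2-en-1-yl (2Z,5S,6E)-2,6-dimethyl-5,8-bis(triethylsilyloxy)octa-2,6-dienoate
Product: 14 (2E)-3-iodo-2-methylprop-2-en-1-yl (2Z,5S,6E)-2,6-dimethyl-8-oxo-5-(triethylsilyloxy)octa-2,6-dienoate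
Conditions: (COCl)2, DMSO, CH2Cl2, −78 to −40 °C; Et3N, −78 °C to rt
Reagents that add atoms: none
Why: Swern oxidation applied directly to a primary triethylsilyl ether; the chlorosulfonium salt desilylates the unhindered primary allylic ether and oxidises it in the same flask, a known selectivity that leaves the secondary ether at C3 in place.

**Step 8**
Reactants: 14 (2E)-3-iodo-2-methylprop-2-en-1-yl (2Z,5S,6E)-2,6-dimethyl-8-oxo-5-(triethylsilyloxy)octa-2,6-dienoate
Product: 15 (3Z,6S,7E,9S,10E)-9-hydroxy-3,7,11-trimethyl-6-(triethylsilyloxy)-1-oxacyclododeca-3,7,10-trien-2-one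
Conditions: CrCl2 (4 equiv), NiCl2 (0.1 equiv), valinol-derived N-[2-(4-isopropyl-4,5-dihydrooxazol-2-yl)-6-methylphenyl]methanesulfonamide (4.4 equiv, the antipode that directs attack to the Si face of C6), Et3N, THF, slow addition to 2 mM, rt
Reagents that add atoms: none
Why: Nozaki–Hiyama–Kishi reaction run intramolecularly at high dilution; the alkenyl iodide is taken up by zerovalent nickel, passed to chromium with retention of the E geometry and added 1,2 to the enal, and the chiral sulfonamide on chromium should choose the Si face (6S), which suits a centre whose two alkenyl arms are locally alike and would defeat a ketone reduction or a resolution.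

**Step 9**
Reactants: 15 (3Z,6S,7E,9S,10E)-9-hydroxy-3,7,11-trimethyl-6-(triethylsilyloxy)-1-oxacyclododeca-3,7,10-trien-2-one
Product: 16 (3Z,6S,7E,9S,10E)-9-(tert-butyldimethylsilyloxy)-3,7,11-trimethyl-6-(triethylsilyloxy)-1-oxacyclododeca-3,7,10-trien-2-one
Conditions: TBSCl, imidazole, DMAP (cat.), DMF, rt
Reagents that add atoms: tert-butyldimethylsilyl chloride CC(C)(C)[Si](C)(C)Cl
Why: Standard silylation under neutral conditions, which avoids ionisation of the bis-allylic carbinol and gives C6 a bulkier, more robust group than C3 for the later stereocontrol and ordered deprotection.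

**Step 10**
Reactants: 16 (3Z,6S,7E,9S,10E)-9-(tert-butyldimethylsilyloxy)-3,7,11-trimethyl-6-(triethylsilyloxy)-1-oxacyclododeca-3,7,10-trien-2-one
Product: 17 (3Z,6S,7E,9S,10E)-9-(tert-butyldimethylsilyloxy)-3,7,11-trimethyl-2-methylidene-6-(triethylsilyloxy)-1-oxacyclododeca-3,7,10-triene
Conditions: Cp2TiMe2 (3 equiv), toluene, 70 °C, dark; pentane, filtration through basic alumina
Reagents that add atoms: dimethyltitanocene C[Ti](C)(C1C=CC=C1)C1C=CC=C1
Why: Petasis methylenation; thermally formed Cp2Ti=CH2 turns the only carbonyl group into the exocyclic enol ether (C8) through an oxatitanacyclobutane, a non-basic reaction known for α,β-unsaturated esters and lactones that leaves silyl ethers and alkene geometries untouched.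

**Step 11**
Reactants: 17 (3Z,6S,7E,9S,10E)-9-(tert-butyldimethylsilyloxy)-3,7,11-trimethyl-2-methylidene-6-(triethylsilyloxy)-1-oxacyclododeca-3,7,10-triene
Product: 18 (2Z,5S,6E,8R,9S)-8-(tert-butyldimethylsilyloxy)-2,6-dimethyl-9-(prop-1-en-2-yl)-5-(triethylsilyloxy)cyclodeca-2,6-dien-1-one
Conditions: toluene (5 mM), solid K2CO3, BHT (cat.), base-washed sealed tube, 125 °C
Reagents that add atoms: none
Why: Proposed new method: a concerted suprafacial [3,3]-sigmatropic (Claisen) shift of the allyl vinyl ether C8=C9–O–C12–C11=C7, in which C9, O, C12, C11 and C7 are ring members and C8 is exocyclic, forms C7–C8 and breaks O–C12, so that O, C12 and C11 leave the ring, C8 enters it and the 12-membered oxacycle becomes the ten-membered carbocycle. The closest known reaction types are the Claisen rearrangement of methylenated lactones, established in the two-atom ring-enlarging mode (vinyl group outside the ring), and the four-atom Ireland–Claisen contraction of macrolactones; the two-atom contraction argued here differs only in which termini of the same six-centre array carry the tether. The carbocycle is closed pericyclically, not by exo or endo attack of a chain end: the chair-like six-centre array is bridged across C9 and C7 by the seven-atom chain C10–C1–C2–C3–C4–C5–C6, and formation of the C9 carbonyl group pays for the medium-ring strain. C7, the only new stereocentre, is controlled by C6: allylic 1,3-strain against the C13 methyl group holds H6 in the alkene plane, and C8 should add anti to the C6–O bond, on the face where C5 stays gauche to the new bond as the closing ring demands, which gives 7S and the anti H6/H7 relationship of the trans-lactone. The step needs periselectivity over the 1,5-hydrogen shift of the Z-dienol ether (C2–H to C8) and over Cope rearrangement of the product 1,5-diene C10=C1–C2–C3–C4=C5; the substrate holds a single allyl vinyl ether, both rivals have higher intrinsic barriers, and the acid-free medium at moderate temperature protects the enol ether and the bis-allylic silyl ether.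

**Step 12**
Reactants: 18 (2Z,5S,6E,8R,9S)-8-(tert-butyldimethylsilyloxy)-2,6-dimethyl-9-(prop-1-en-2-yl)-5-(triethylsilyloxy)cyclodeca-2,6-dien-1-one
Product: 20 (1R,2Z,5S,6E,8R,9S)-8-(tert-butyldimethylsilyloxy)-2,6-dimethyl-9-(prop-1-en-2-yl)cyclodeca-2,6-diene-1,5-diol, via C9 carbinol triethylsilyl ether 19 (not isolated)
Conditions: (S)-Me-CBS (0.5 equiv), catecholborane, toluene, −78 °C; then MeOH, PPTS (cat.), 0 °C to rt
Reagents that add atoms: none
Why: Corey–Bakshi–Shibata reduction, in which the 2-methylalkenyl side (C10) acts as the large group so that the (S)-catalyst should give 9R by 1,2-reduction and catecholborane at low temperature spares the alkenes, followed by acid-catalysed methanolysis that removes the triethylsilyl but not the tert-butyldimethylsilyl ether.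

**Step 13**
Reactants: 20 (1R,2Z,5S,6E,8R,9S)-8-(tert-butyldimethylsilyloxy)-2,6-dimethyl-9-(prop-1-en-2-yl)cyclodeca-2,6-diene-1,5-diol
Product: 21 (1R,2Z,5S,6E,8R,9S)-8-(tert-butyldimethylsilyloxy)-2,6-dimethyl-9-(prop-1-en-2-yl)cyclodeca-2,6-diene-1,5-diyl diacetate
Conditions: Ac2O, pyridine, DMAP (cat.), CH2Cl2, 0 °C to rt
Reagents that add atoms: acetic anhydride CC(=O)OC(C)=O
Why: Standard double acetylation with retention at C3 and C9, which installs both acetates of the target at once and deactivates both ring alkenes towards the next step.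

**Step 14**
Reactants: 21 (1R,2Z,5S,6E,8R,9S)-8-(tert-butyldimethylsilyloxy)-2,6-dimethyl-9-(prop-1-en-2-yl)cyclodeca-2,6-diene-1,5-diyl diacetate
Product: 23 (1R,2Z,5S,6E,8S,9S)-8-(tert-butyldimethylsilyloxy)-9-[(2R)-1-hydroxypropan-2-yl]-2,6-dimethylcyclodeca-2,6-diene-1,5-diyl diacetate, via B-alkyl-9-BBN adduct 22 (not isolated)
Conditions: 9-BBN, THF, 0 °C to rt; NaBO3·4H2O, THF/H2O, rt
Reagents that add atoms: 9-borabicyclo[3.3.1]nonane B1C2CCCC1CCC2; sodium perborate [Na+].[O-]OB=O
Why: Hydroboration–oxidation; 9-BBN strongly prefers the 1,1-disubstituted alkene to the two hindered trisubstituted ring alkenes, and with C11=C12 eclipsing C7–H it should approach from the face turned away from the C6 silyloxy group and give 11R, the sense known for trans-2-isopropenylcyclohexyl ethers of the isopulegol type.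

**Step 15**
Reactants: 23 (1R,2Z,5S,6E,8S,9S)-8-(tert-butyldimethylsilyloxy)-9-[(2R)-1-hydroxypropan-2-yl]-2,6-dimethylcyclodeca-2,6-diene-1,5-diyl diacetate
Product: 24 (1R,2Z,5S,6E,8S,9S)-8-hydroxy-9-[(2R)-1-hydroxypropan-2-yl]-2,6-dimethylcyclodeca-2,6-diene-1,5-diyl diacetate
Conditions: HF·pyridine, pyridine/THF, 0 °C to rt
Reagents that add atoms: none
Why: Buffered fluoride desilylation, mild enough for the acetates and for the acid-sensitive cyclodecadiene.

**Step 16**
Reactants: 24 (1R,2Z,5S,6E,8S,9S)-8-hydroxy-9-[(2R)-1-hydroxypropan-2-yl]-2,6-dimethylcyclodeca-2,6-diene-1,5-diyl diacetate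
Product: 27 (3R,3aS,5R,6Z,9S,10E,11aS)-3,6,10-trimethyl-2-oxo-2,3,3a,4,5,8,9,11a-octahydrocyclodeca[b]furan-5,9-diyl diacetate, via hydroxy aldehyde 25 (not isolated), via lactol 26 (not isolated)
Conditions: TEMPO (20 mol %), PhI(OAc)2 (2.5 equiv), CH2Cl2, rt
Reagents that add atoms: none
Why: TEMPO/PhI(OAc)2 oxidative lactonisation of a 1,4-diol; the primary alcohol is oxidised first, the aldehyde closes on the C6 hydroxyl group (5-exo-trig) and the lactol is oxidised on, under conditions too mild to epimerise C11.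

**Compound list**
1 | (2E)-4-acetoxy-2-methylbut-2-enal | CC(=O)OC/C=C(\C)C=O | starting material
2 | allyltributylstannane | C=CC[Sn](CCCC)(CCCC)CCCC | starting material
3 | (2E,4S)-4-hydroxy-3-methylhepta-2,6-dien-1-yl acetate | CC(=O)OC/C=C(\C)[C@@H](O)CC=C | intermediate
4 | methacryloyl chloride | CC(=C)C(=O)Cl | starting material
5 | (2E,4S)-1-acetoxy-3-methylhepta-2,6-dien-4-yl methacrylate | CC(=O)OC/C=C(\C)[C@@H](OC(=O)C(C)=C)CC=C | intermediate
6 | (6S)-6-[(2E)-4-acetoxybut-2-en-2-yl]-3-methyl-5,6-dihydro-2H-pyran-2-one | CC(=O)OC/C=C(\C)[C@@H]1CC=C(C)C(=O)O1 | intermediate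
7 | lithium (2Z,5S,6E)-5,8-dihydroxy-2,6-dimethylocta-2,6-dienoate | [Li+].[O-]C(=O)/C(C)=C\C[C@H](O)/C(C)=C/CO | intermediate
8 | triethylsilyl (2Z,5S,6E)-2,6-dimethyl-5,8-bis(triethylsilyloxy)octa-2,6-dienoate | CC[Si](CC)(CC)OC(=O)/C(C)=C\C[C@H](O[Si](CC)(CC)CC)/C(C)=C/CO[Si](CC)(CC)CC | intermediate
9 | (2Z,5S,6E)-2,6-dimethyl-5,8-bis(triethylsilyloxy)octa-2,6-dienoic acid | OC(=O)/C(C)=C\C[C@H](O[Si](CC)(CC)CC)/C(C)=C/CO[Si](CC)(CC)CC | intermediate
10 | prop-2-yn-1-ol | C#CCO | starting material
11 | dimethylaluminium (2E)-3-(dimethylalumanyl)-2-methylprop-2-en-1-olate | C[Al](C)OC/C(C)=C/[Al](C)C | intermediate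
12 | (2E)-3-iodo-2-methylprop-2-en-1-ol | OC/C(C)=C/I | intermediate
13 | (2E)-3-iodo-2-methylprop-2-en-1-yl (2Z,5S,6E)-2,6-dimethyl-5,8-bis(triethylsilyloxy)octa-2,6-dienoate | I/C=C(\C)COC(=O)/C(C)=C\C[C@H](O[Si](CC)(CC)CC)/C(C)=C/CO[Si](CC)(CC)CC | intermediate
14 | (2E)-3-iodo-2-methylprop-2-en-1-yl (2Z,5S,6E)-2,6-dimethyl-8-oxo-5-(triethylsilyloxy)octa-2,6-dienoate | I/C=C(\C)COC(=O)/C(C)=C\C[C@H](O[Si](CC)(CC)CC)/C(C)=C/C=O | intermediate
15 | (3Z,6S,7E,9S,10E)-9-hydroxy-3,7,11-trimethyl-6-(triethylsilyloxy)-1-oxacyclododeca-3,7,10-trien-2-one | C/C1=C/C[C@H](O[Si](CC)(CC)CC)/C(C)=C/[C@@H](O)/C=C(\C)COC1=O | intermediate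
16 | (3Z,6S,7E,9S,10E)-9-(tert-butyldimethylsilyloxy)-3,7,11-trimethyl-6-(triethylsilyloxy)-1-oxacyclododeca-3,7,10-trien-2-one | C/C1=C/C[C@H](O[Si](CC)(CC)CC)/C(C)=C/[C@@H](O[Si](C)(C)C(C)(C)C)/C=C(\C)COC1=O | intermediate
17 | (3Z,6S,7E,9S,10E)-9-(tert-butyldimethylsilyloxy)-3,7,11-trimethyl-2-methylidene-6-(triethylsilyloxy)-1-oxacyclododeca-3,7,10-triene | C/C1=C/C[C@H](O[Si](CC)(CC)CC)/C(C)=C/[C@@H](O[Si](C)(C)C(C)(C)C)/C=C(\C)COC1=C | intermediate
18 | (2Z,5S,6E,8R,9S)-8-(tert-butyldimethylsilyloxy)-2,6-dimethyl-9-(prop-1-en-2-yl)-5-(triethylsilyloxy)cyclodeca-2,6-dien-1-one | C/C1=C/C[C@H](O[Si](CC)(CC)CC)/C(C)=C/[C@@H](O[Si](C)(C)C(C)(C)C)[C@H](C(C)=C)CC1=O | intermediate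
19 | (1R,2Z,5S,6E,8R,9S)-8-(tert-butyldimethylsilyloxy)-2,6-dimethyl-9-(prop-1-en-2-yl)-5-(triethylsilyloxy)cyclodeca-2,6-dien-1-ol | C/C1=C/C[C@H](O[Si](CC)(CC)CC)/C(C)=C/[C@@H](O[Si](C)(C)C(C)(C)C)[C@H](C(C)=C)C[C@H]1O | intermediate
20 | (1R,2Z,5S,6E,8R,9S)-8-(tert-butyldimethylsilyloxy)-2,6-dimethyl-9-(prop-1-en-2-yl)cyclodeca-2,6-diene-1,5-diol | C/C1=C/C[C@H](O)/C(C)=C/[C@@H](O[Si](C)(C)C(C)(C)C)[C@H](C(C)=C)C[C@H]1O | intermediate
21 | (1R,2Z,5S,6E,8R,9S)-8-(tert-butyldimethylsilyloxy)-2,6-dimethyl-9-(prop-1-en-2-yl)cyclodeca-2,6-diene-1,5-diyl diacetate | C/C1=C/C[C@H](OC(C)=O)/C(C)=C/[C@@H](O[Si](C)(C)C(C)(C)C)[C@H](C(C)=C)C[C@H]1OC(C)=O | intermediate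
22 | B-alkyl-9-BBN adduct of 21 (boron on C12, new hydrogen on C11 placed as in 23) | C/C1=C/C[C@H](OC(C)=O)/C(C)=C/[C@@H](O[Si](C)(C)C(C)(C)C)[C@H]([C@@H](C)CB2C3CCCC2CCC3)C[C@H]1OC(C)=O | intermediate
23 | (1R,2Z,5S,6E,8S,9S)-8-(tert-butyldimethylsilyloxy)-9-[(2R)-1-hydroxypropan-2-yl]-2,6-dimethylcyclodeca-2,6-diene-1,5-diyl diacetate | C/C1=C/C[C@H](OC(C)=O)/C(C)=C/[C@@H](O[Si](C)(C)C(C)(C)C)[C@H]([C@@H](C)CO)C[C@H]1OC(C)=O | intermediate
24 | (1R,2Z,5S,6E,8S,9S)-8-hydroxy-9-[(2R)-1-hydroxypropan-2-yl]-2,6-dimethylcyclodeca-2,6-diene-1,5-diyl diacetate | C/C1=C/C[C@H](OC(C)=O)/C(C)=C/[C@@H](O)[C@H]([C@@H](C)CO)C[C@H]1OC(C)=O | intermediate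
25 | (1R,2Z,5S,6E,8S,9S)-8-hydroxy-2,6-dimethyl-9-[(2R)-1-oxopropan-2-yl]cyclodeca-2,6-diene-1,5-diyl diacetate | C/C1=C/C[C@H](OC(C)=O)/C(C)=C/[C@@H](O)[C@H]([C@@H](C)C=O)C[C@H]1OC(C)=O | intermediate
26 | lactol of 25 (C12 hemiacetal closed on the C6 oxygen, C12 unassigned) | C/C1=C/C[C@H](OC(C)=O)/C(C)=C/[C@H]2OC(O)[C@H](C)[C@@H]2C[C@H]1OC(C)=O | intermediate
27 | (3R,3aS,5R,6Z,9S,10E,11aS)-3,6,10-trimethyl-2-oxo-2,3,3a,4,5,8,9,11a-octahydrocyclodeca[b]furan-5,9-diyl diacetate; germacrane locants 3S,6S,7S,9R,11R, 1(10)Z, 4E | CC(=O)O[C@H]1C/C=C(/C)[C@H](OC(C)=O)C[C@@H]2[C@@H](/C=C/1C)OC(=O)[C@@H]2C | target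

**Step count**
Total step count: 16. Longest linear sequence: 15 (steps 1–4 and 6–16, from 1). Step 5 is a one-step side branch.

**Steps most likely to fail**

First, step 11. The bridged six-centre array may be out of reach of the preferred conformers of the 12-membered ring. In that case the 1,5-hydrogen shift of the dienol ether, Cope rearrangement of the product at the temperature then needed, or attack on the wrong alkene face could take over. The fallback uses known chemistry, sets out from 16 and comes back at 18. It makes the same C7–C8 bond through a fused rather than a bridged array and at lower temperature, by an anion-accelerated decarboxylative Claisen (Carroll) rearrangement.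
- Lactone 16 is opened by crossed Claisen condensation with lithio tert-butyl acetate (THF, −78 °C) to the seco β-keto ester F1.
- Heating in toluene at high dilution exchanges tert-butanol for the C12 hydroxyl group and closes the 14-membered β-keto lactone F2.
- Its dianion (LDA, THF, −78 °C to reflux) rearranges to the ring-contracted β-keto acid F3. This is a four-atom lactone contraction of the ester-enolate Claisen type.
- Gentle warming removes CO2 and gives 18.

Second, step 8. Oligomerisation may compete with ring closure. Facial selectivity at the aldehyde may also be poor if the conformational preference of the forming ring overrides the ligand. The fallback sets out from 14 and comes back at 15. It gives up face-selective C–C bond formation and supplies C6 by separation and redox recycling.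
- Ligand-free closure (CrCl2, NiCl2 cat., DMSO/THF, high dilution) gives 15 together with its C6 epimer F4, a diastereomer that can be removed by chromatography.
- This epimer is oxidised with MnO2 to the cross-conjugated macrocyclic dienone F5.
- The dienone is reduced again (NaBH4, CeCl3·7H2O, MeOH, −78 °C) and the mixture is re-separated, so that material is funnelled into 15.

Third, step 14. The strained E-alkene C4=C5 may be hydroborated in competition, and facial selectivity at C11 may be poor in the flexible ring. The fallback sets out from 21 and comes back at 23. It replaces the uncatalysed four-centre addition by metal-hydride insertion, whose chemoselectivity rests on alkene coordination that trisubstituted alkenes cannot achieve.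
- Pinacolborane with [Ir(cod)Cl]2 and dppe (THF, rt) gives the isolable pinacol boronate F6.
- C11 epimers can be separated at this stage.
- Oxidation with NaBO3·4H2O then gives 23.

**Further compounds**
F1 | step 11 | tert-butyl (4Z,7S,8E,10S,11E)-10-(tert-butyldimethylsilyloxy)-13-hydroxy-4,8,12-trimethyl-3-oxo-7-(triethylsilyloxy)trideca-4,8,11-trienoate | CC(C)(C)OC(=O)CC(=O)/C(C)=C\C[C@H](O[Si](CC)(CC)CC)/C(C)=C/[C@@H](O[Si](C)(C)C(C)(C)C)/C=C(\C)CO
F2 | step 11 | (5Z,8S,9E,11S,12E)-11-(tert-butyldimethylsilyloxy)-5,9,13-trimethyl-8-(triethylsilyloxy)-1-oxacyclotetradeca-5,9,12-triene-2,4-dione | C/C1=C/C[C@H](O[Si](CC)(CC)CC)/C(C)=C/[C@@H](O[Si](C)(C)C(C)(C)C)/C=C(\C)COC(=O)CC1=O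
F3 | step 11 | (3Z,6S,7E,9R,10S)-9-(tert-butyldimethylsilyloxy)-3,7-dimethyl-2-oxo-10-(prop-1-en-2-yl)-6-(triethylsilyloxy)cyclodeca-3,7-diene-1-carboxylic acid (C1 unassigned) | C/C1=C/C[C@H](O[Si](CC)(CC)CC)/C(C)=C/[C@@H](O[Si](C)(C)C(C)(C)C)[C@H](C(C)=C)C(C(=O)O)C1=O
F4 | step 8 | (3Z,6S,7E,9R,10E)-9-hydroxy-3,7,11-trimethyl-6-(triethylsilyloxy)-1-oxacyclododeca-3,7,10-trien-2-one | C/C1=C/C[C@H](O[Si](CC)(CC)CC)/C(C)=C/[C@H](O)/C=C(\C)COC1=O
F5 | step 8 | (3Z,6S,7E,10E)-3,7,11-trimethyl-6-(triethylsilyloxy)-1-oxacyclododeca-3,7,10-triene-2,9-dione | C/C1=C/C[C@H](O[Si](CC)(CC)CC)/C(C)=C/C(=O)/C=C(\C)COC1=O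
F6 | step 14 | (1R,2Z,5S,6E,8S,9S)-8-(tert-butyldimethylsilyloxy)-2,6-dimethyl-9-[(2S)-1-(4,4,5,5-tetramethyl-1,3,2-dioxaborolan-2-yl)propan-2-yl]cyclodeca-2,6-diene-1,5-diyl diacetate | C/C1=C/C[C@H](OC(C)=O)/C(C)=C/[C@@H](O[Si](C)(C)C(C)(C)C)[C@H]([C@@H](C)CB2OC(C)(C)C(C)(C)O2)C[C@H]1OC(C)=O
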